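Friday's run stops.

| flask | electrophile | nucleophile | solid base | remark | time |
|---|---|---|---|---|---|
| Friday's | 0.16 M | 0.27 M | 0.16 M | run made earlier |  |
| Thursday's | 0.16 M | 1.2 M | 0.16 M | run made earlier |  |
| cedar | 0.16 M | 0.420 M | 0.160 M |  | 12 h |
| oak | 0.16 M | 0.830 M | 0.160 M |  | 12 h |
| elm | 0.16 M | 0.210 M | 0.160 M |  | 12 h |

- Friday's (time / h: electrophile / %, product / %): 1.33: 20, 80; 2.50: 16, 84; 4.00: 20, 83; 5.00: 18, 82; 6.00: 21, 83; 8.00: 17, 87
- Thursday's (time / h: electrophile / %, product / %): 0.667: 0, 97; 1.00: 3, 99; 1.50: 1, 98; 2.50: 1, 101; 4.00: 0, 98; 6.00: 1, 100; 8.00: 0, 98

(scatter of a reading: 2 percentage points)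

- solid, in amounts per volume of the solution: solid base
- the analysis behind the earlier runs scatters by 2 percentage points, standard deviation
- at the start none of the solid base is in solution

- part of the electrophile that has reacted at the end, cedar
- part of the electrophile that has reacted at the end, oak
- part of the electrophile that has reacted at the end, elm
- what raising the concentration of nucleophile from its lowest to its highest value here does to the part of the electrophile that has reacted (changes below 5 percentage points count as none) (it rises / it falls / no change)

Friday's electrophile peak reads 20% at 1.33 h and 17% at 8.00 h, a drift near the scatter, and product averages 83.2%. Thursday's run differs from it in the nucleophile charge, and it reaches 98% product. So this reckoning reads Friday's stop as the nucleophile's end: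

nucleophile used per product = 0.27 M / (0.16 M × 83.2%) = 2.03

This number, read from Friday's scattered readings, is the nucleophile used per electrophile reacted. Folded with a flask's charges, it gives the reach: the nucleophile charged over this number times the electrophile charged. On this reckoning, below one nucleophile is the limiting reagent and the reach is the part reacted, and above one the electrophile goes first.

elm: 0.210 M / (2.03 × 0.16 M) = 0.647

cedar: 0.420 M / (2.03 × 0.16 M) = 1.29

oak: 0.830 M / (2.03 × 0.16 M) = 2.56

Is one number enough? Thursday's reach is 3.70, above one, and its last electrophile reading is 0%, as the rule expects, though that run helped to choose the rule. Friday's readings stay flat within the scatter from the first one on, and 12 h lies beyond the last, so this reckoning carries no term for time. Cedar, oak and elm carry the solid base charge of both runs, so this reckoning carries no term for the base either. The reckoning therefore gives 64.7% for elm, complete reaction for cedar and oak, and a rise.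

The forecast, holding that “the stall looks more like nucleophile running out”, gave 96% for cedar, 99% for oak and 70% for elm, and said it rises; this reckoning has 64.7% on elm and complete reaction on cedar.

The flask gives 99.8% for cedar, >99.9% for oak and 65.2% for elm, and it rises by 35 percentage points. At the end of elm, protonated nucleophile stands at 0.100 M, far above the salt of the base at 0.00183 M, beside product at 0.104 M.

    solid base ⇌ free base, rate k1*(cs1 - [free base]) while solid is left; crystals form when [free base] > cs1 (solubility = 19.0 mM, k = 0.630 h⁻¹)
    electrophile + nucleophile ⇌ acid set free + product (K = 0.730, k = 34.0 M⁻¹ h⁻¹)
    acid set free + free base ⇌ salt of the base, settled at all times (K = 46.0 M⁻¹)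
    nucleophile + acid set free ⇌ protonated nucleophile, settled at all times (K = 8900 M⁻¹)

With 0.084 M of nucleophile and elm's other charges, the reach is 0.084 M / (2.03 × 0.16 M) = 0.259, so 25.9% should react. The computed flask gives 27.5%, with 1.8% of its nucleophile still free.

All runs come from a simulation for substances that don't exist; scatter was added.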